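**Retrosynthetic overview**
1. Locants: C1 exocyclic CHBr, C2 enol-ether carbon, C3 methyl-bearing epoxide carbon, C4 epoxide CH, C5 CH2, C6 fusion CH, C7 methyl-bearing C–O fusion carbon, C8 and C9 CH2, C10 CHBr, C11 CMe2. Ring A is the cyclohexane C6–C11 and ring B is the oxepane O/C2–C7.
2. Feature used: quaternary C7 carries the ring B oxygen and a methyl group and is bonded to C6. C7 and C6 are therefore read as the α-carbon and the carbonyl carbon of 2-methyloxepan-3-one (ring B intact), and C8–C11 as butenone. Cutting C7–C8 and C6–C11 removes ring A.
3. Endgame disconnections: the (E)-C1HBr unit comes from a C2 lactone by dibromoolefination and loss of one bromine, and the epoxide from a C3(Me)=C4 enoate. C2=O comes from the oxepane CH2 (RuO4) and C10–Br from inversion of an axial alcohol. C6–H comes from radical hydrogenation and the C11 methyls from deconjugative alkylation.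
4. Ring order: ring B first (rhodium carbenoid O–H insertion), ring A second (auxiliary-controlled Michael–aldol annulation, which sets C7), epoxide last. C6, C10, C3 and C4 are relayed from C7.

Key step: step 6

**Remarks**
- β denotes the face of the C7 methyl group and α the face of C6–H.
- Assumption: the (S)-amine should direct butenone to the same spatial face as in the 2-methylcyclohexanone series, with the ring oxygen taking the place of a ring CH2. This corresponds to 7R. If the sense were opposite, the (R)-amine would be used.
- Assumption: [Ph3PCHBr2]Br is taken as a catalogue reagent (otherwise it is made from CBr4, PPh3 and water). Dimethyldioxirane (DMDO) is used as its standard acetone solution.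

**Step 1**
Reactants: 1 δ-valerolactone; 2 ethyl diazoacetate
Product: 3 ethyl 2-diazo-7-hydroxy-3-oxoheptanoate
Conditions: LiN(i-Pr)2, THF, −78 °C; AcOH quench
Reagents that add atoms: none
Why: Claisen-type acylation of ethyl lithiodiazoacetate by the lactone opens the ring and is an established entry to ω-hydroxy α-diazo β-keto esters; the stabilised product anion resists a second addition.

**Step 2**
Reactants: 3 ethyl 2-diazo-7-hydroxy-3-oxoheptanoate
Product: 4 ethyl 3-oxooxepane-2-carboxylate (racemic)
Conditions: Rh2(OAc)4 (1 mol %), CH2Cl2, reflux, slow addition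
Reagents that add atoms: none
Why: Intramolecular rhodium carbenoid O–H insertion forms the O–C7 bond and closes ring B, a closure that is well established for seven-membered cyclic ethers from this class of hydroxy diazo keto ester.

**Step 3**
Reactants: 4 ethyl 3-oxooxepane-2-carboxylate
Product: 5 ethyl 2-methyl-3-oxooxepane-2-carboxylate (racemic)
Conditions: MeI, K2CO3, acetone, rt to reflux
Reagents that add atoms: iodomethane, CI
Why: C-alkylation of the β-keto ester enolate with a soft electrophile places the C7 methyl group; the racemic centre is of no consequence because it is flattened again in step 6.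

**Step 4**
Reactants: 5 ethyl 2-methyl-3-oxooxepane-2-carboxylate
Product: 6 2-methyloxepan-3-one (racemic)
Conditions: LiCl, H2O, DMSO, 150 °C
Reagents that add atoms: none
Why: Krapcho dealkoxycarbonylation removes the ester under near-neutral conditions and so avoids the retro-Claisen ring opening that hydroxide would cause on a non-enolisable β-keto ester.

**Step 5**
Reactants: 6 2-methyloxepan-3-one; 7 (S)-1-phenylethylamine
Product: 8 N-[(S)-1-phenylethyl]imine of 2-methyloxepan-3-one (mixture at C7 and at C=N)
Conditions: TsOH (cat.), toluene, Dean–Stark, reflux
Reagents that add atoms: none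
Why: Azeotropic ketone–amine condensation should give the imine; its C7 epimers and C=N isomers interconvert through the enamine tautomers, so the mixture can be used as such.

**Step 6**
Reactants: 8 N-[(S)-1-phenylethyl]imine of 2-methyloxepan-3-one; 9 methyl vinyl ketone
Product: 12 bicyclic enone (7R; ring B oxepane fused to ring A cyclohexenone; C10=O; C6=C11), via Michael adduct imine 10 (not isolated), via diketone 11 (not isolated)
Conditions: THF, hydroquinone (trace), rt, 3 d; 20% aq AcOH, rt; crude 11, NaOMe (0.3 equiv), MeOH, 60 °C
Reagents that add atoms: none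
Why: Imine 8 equilibrates with its more substituted secondary enamine (C6=C7), which adds to butenone 9 through a compact chair-like aza-ene transition state in which the N–H proton passes to the acceptor α-carbon as C7–C8 forms, giving 10; aqueous acetic acid then frees diketone 11 and the auxiliary, and methoxide triggers the aldol condensation. The closest known chemistry is the deracemising Michael alkylation of 1-phenylethylamine imines of 2-substituted cyclanones, 2-methyl oxa- and thiacyclopentan-3-ones included, followed by Robinson annulation, so the seven-membered α-oxygenated ketone only extends the ring size. Ring A closes by a 6-(enolexo)-exo-trig aldol addition of the C11 methyl ketone enolate to the C6 carbonyl, and E1cB loss of water installs C6=C11. C7, the only new stereocentre, is controlled by the auxiliary: in the reactive enamine conformer the benzylic C–H points toward C5 to minimise allylic strain, the phenyl group covers one face and 9 enters from the other, which with the (S)-amine should give 7R, and both enantiomers of 6 converge because C7 is planar in the enamine. The step needs alkylation at C7 rather than C5, which is secured because the C5=C6 enamine would press its N-substituent against the C7 substituents when N–H is held syn to the nucleophilic carbon, whereas the C6=C7 enamine, favoured by the methyl group and the ring oxygen, turns it toward the unsubstituted C5; a second alkylation is excluded because 10 has no hydrogen left at C7. Among the possible aldol modes only C11 to C6 can dehydrate to a conjugated enone, the others being reversible.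

**Step 7**
Reactants: 12 bicyclic enone
Product: 13 β,γ-unsaturated ketone (7R; C11 gem-dimethyl; C10=O; C5=C6)
Conditions: KOt-Bu (2.5 equiv), t-BuOH, rt; MeI (3 equiv)
Reagents that add atoms: iodomethane, CI
Why: Deconjugative double α-alkylation of the extended dienolate, the classical gem-dimethylation of 4-en-3-one systems, methylates C11 twice and leaves the alkene at C5=C6 without touching C7.

**Step 8**
Reactants: 13 β,γ-unsaturated ketone
Product: 14 trans-fused ketone (6R,7R; C6–H α and anti to the C7 methyl)
Conditions: Mn(dpm)3 (10 mol %), PhSiH3, t-BuOOH, i-PrOH, rt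
Reagents that add atoms: none
Why: In this metal-hydride hydrogen atom transfer hydrogenation (Mukaiyama type) a hydrogen atom adds to the accessible C5, and the tertiary C6 radical should take its hydrogen from the α face because the β face is closed by the syn-axial methyls at C7 and C11, which sets 6R (trans fusion); no metal surface is present that could hydrogenolyse the allylic C7–O bond.

**Step 9**
Reactants: 14 trans-fused ketone
Product: 15 axial alcohol (6R,7R,10S; C10–OH α and cis to C6–H)
Conditions: LiBH(s-Bu)3, THF, −78 °C; then H2O2, aq NaOH (cat.), 0 °C
Reagents that add atoms: none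
Why: The bulky trialkylborohydride avoids the axial trajectory flanked by the axial hydrogens at C6 and C8 and delivers hydride equatorially, as in the reduction of 4,4-dimethyl-3-keto terpenoids to their axial 3α-alcohols, which sets 10S.

**Step 10**
Reactants: 15 axial alcohol
Product: 16 equatorial bromide (6R,7R,10R; C10–Br β)
Conditions: CBr4, P(n-Oct)3, toluene, 70 °C
Reagents that add atoms: carbon tetrabromide, BrC(Br)(Br)Br
Why: In this Appel reaction the axial oxyphosphonium group is displaced by bromide in an SN2 process from the equatorial side, so inversion gives 10R; the small, strongly activating trialkylphosphine is the variant used for neopentylic secondary carbinols next to a gem-dimethyl group.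

**Step 11**
Reactants: 16 equatorial bromide
Product: 17 ε-lactone (C2=O; 6R,7R,10R)
Conditions: RuCl3·xH2O (5 mol %), NaIO4, CCl4/MeCN/H2O, rt
Reagents that add atoms: sodium periodate (oxygen passed on through RuO4), [Na+].[O-]I(=O)(=O)=O
Why: RuO4 oxidation of an ether to a lactone can only occur at C2 because the other ether carbon, C7, is quaternary, as in the oxidation of related tertiary-alkyl cyclic terpene ethers to their lactones; the alkyl bromide is inert.

**Step 12**
Reactants: 17 ε-lactone
Product: 18 C3-phenylselanyl lactone (C3 epimers)
Conditions: LiN(i-Pr)2, THF, −78 °C; PhSeBr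
Reagents that add atoms: benzeneselenenyl bromide, Br[Se]c1ccccc1
Why: α-Selenenylation of the lactone enolate is standard; the equatorial neopentylic C10 bromide has no antiperiplanar hydrogen and should survive the amide base at low temperature.

**Step 13**
Reactants: 18 C3-phenylselanyl lactone
Product: 20 α,β-unsaturated lactone (C3=C4), via selenoxide 19 (not isolated)
Conditions: 30% H2O2, pyridine, CH2Cl2, 0 °C to rt
Reagents that add atoms: none
Why: Selenoxide syn-elimination can only remove a hydrogen from C4, so the C3=C4 alkene forms without regiochemical ambiguity.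

**Step 14**
Reactants: 20 α,β-unsaturated lactone
Product: 22 C3-bromo unsaturated lactone, via vicinal dibromide 21 (not isolated)
Conditions: Br2, CH2Cl2, 0 °C to rt; Et3N, 0 °C
Reagents that add atoms: bromine, BrBr
Why: Bromine addition followed by E1cB loss of HBr through the acidic C3–H gives the α-bromo enoate, as in the standard preparation of 3-bromo-5,6-dihydropyran-2-one.

**Step 15**
Reactants: 22 C3-bromo unsaturated lactone
Product: 23 C3-methyl unsaturated lactone (C3(Me)=C4)
Conditions: MeZnCl, Pd(PPh3)4 (5 mol %), THF, rt to 50 °C
Reagents that add atoms: methylzinc chloride, C[Zn]Cl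
Why: In this Negishi coupling zerovalent palladium inserts into the activated alkenyl C3–Br bond and leaves the hindered secondary C10–Br alone; attaching the methyl group to a preformed C3=C4 avoids the endo/exo ambiguity of eliminating from an α-methyl-α-selanyl lactone.

**Step 16**
Reactants: 23 C3-methyl unsaturated lactone
Product: 24 α-epoxy lactone (3S,4S,6R,7R,10R)
Conditions: DMDO, acetone/CH2Cl2, rt
Reagents that add atoms: dimethyldioxirane, CC1(C)OO1
Why: Concerted dioxirane epoxidation of an enoate should take place on the α face, anti to the C7 methyl group that overhangs the β face of the twisted ring B, and sets 3S and 4S together under neutral conditions.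

**Step 17**
Reactants: 24 α-epoxy lactone
Product: 25 dibromomethylene enol ether (C2=C1Br2; 3S,4S,6R,7R,10R)
Conditions: [Ph3PCHBr2]Br, KOt-Bu, THF, 0 °C; then 24, rt to reflux
Reagents that add atoms: (dibromomethyl)triphenylphosphonium bromide, BrC(Br)[P+](c1ccccc1)(c1ccccc1)c1ccccc1.[Br-]
Why: Wittig-type (Ramirez) dibromoolefination of lactone carbonyls is known for α-oxygenated sugar lactones, and 24 is likewise α-oxygenated and cannot enolise; generating the ylide with base keeps Ph3PBr2, which would open the epoxide, out of the flask.

**Step 18**
Reactants: 25 dibromomethylene enol ether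
Product: 26 target CNP0375295.2 (1E,3S,4S,6R,7R,10R)
Conditions: Bu3SnH (1.05 equiv, slow addition), Pd(PPh3)4 (5 mol %), toluene, rt
Reagents that add atoms: none
Why: In the palladium-catalysed stereoselective hydrogenolysis of a 1,1-dibromoalkene, oxidative addition occurs at the less hindered C–Br bond (cis to the ring oxygen, trans to quaternary C3) and hydride transfer with retention leaves the bromine cis to C3, which is the E geometry.

**Compound list**
1 | δ-valerolactone | O=C1CCCCO1 | starting material
2 | ethyl diazoacetate | CCOC(=O)C=[N+]=[N-] | starting material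
3 | ethyl 2-diazo-7-hydroxy-3-oxoheptanoate | CCOC(=O)C(=[N+]=[N-])C(=O)CCCCO | intermediate
4 | ethyl 3-oxooxepane-2-carboxylate (racemic) | CCOC(=O)C1OCCCCC1=O | intermediate
5 | ethyl 2-methyl-3-oxooxepane-2-carboxylate (racemic) | CCOC(=O)C1(C)OCCCCC1=O | intermediate
6 | 2-methyloxepan-3-one (racemic) | CC1OCCCCC1=O | intermediate
7 | (S)-1-phenylethylamine | C[C@H](N)c1ccccc1 | starting material
8 | N-[(S)-1-phenylethyl]imine of 2-methyloxepan-3-one | C[C@H](N=C1CCCCOC1C)c1ccccc1 | intermediate
9 | methyl vinyl ketone | CC(=O)C=C | starting material
10 | (S)-1-phenylethyl imine of (R)-2-methyl-2-(3-oxobutyl)oxepan-3-one (not isolated) | C[C@H](N=C1CCCCO[C@]1(C)CCC(C)=O)c1ccccc1 | intermediate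
11 | (R)-2-methyl-2-(3-oxobutyl)oxepan-3-one (not isolated) | C[C@]1(CCC(C)=O)OCCCCC1=O | intermediate
12 | bicyclic enone, 7R, C10=O, C6=C11 | C[C@@]12CCC(=O)C=C1CCCCO2 | intermediate
13 | β,γ-unsaturated ketone, 7R, C11 gem-dimethyl, C5=C6 | CC1(C)C(=O)CC[C@@]2(C)OCCCC=C12 | intermediate
14 | trans-fused ketone, 6R,7R | CC1(C)C(=O)CC[C@@]2(C)OCCCC[C@H]12 | intermediate
15 | axial C10 alcohol, 6R,7R,10S | CC1(C)[C@@H](O)CC[C@@]2(C)OCCCC[C@H]12 | intermediate
16 | equatorial C10 bromide, 6R,7R,10R | CC1(C)[C@H](Br)CC[C@@]2(C)OCCCC[C@H]12 | intermediate
17 | ε-lactone, C2=O | CC1(C)[C@H](Br)CC[C@@]2(C)OC(=O)CCC[C@H]12 | intermediate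
18 | C3-phenylselanyl lactone (C3 epimers) | CC1(C)[C@H](Br)CC[C@@]2(C)OC(=O)C([Se]c3ccccc3)CC[C@H]12 | intermediate
19 | C3 selenoxide (not isolated) | CC1(C)[C@H](Br)CC[C@@]2(C)OC(=O)C([Se](=O)c3ccccc3)CC[C@H]12 | intermediate
20 | α,β-unsaturated lactone, C3=C4 | CC1(C)[C@H](Br)CC[C@@]2(C)OC(=O)C=CC[C@H]12 | intermediate
21 | C3,C4-dibromo lactone (not isolated) | CC1(C)[C@H](Br)CC[C@@]2(C)OC(=O)C(Br)C(Br)C[C@H]12 | intermediate
22 | C3-bromo unsaturated lactone | CC1(C)[C@H](Br)CC[C@@]2(C)OC(=O)C(Br)=CC[C@H]12 | intermediate
23 | C3-methyl unsaturated lactone | CC1(C)[C@H](Br)CC[C@@]2(C)OC(=O)C(C)=CC[C@H]12 | intermediate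
24 | α-epoxy lactone, 3S,4S,6R,7R,10R | CC1(C)[C@H](Br)CC[C@@]2(C)OC(=O)[C@@]3(C)O[C@H]3C[C@H]12 | intermediate
25 | dibromomethylene enol ether, 3S,4S,6R,7R,10R | CC1(C)[C@H](Br)CC[C@@]2(C)OC(=C(Br)Br)[C@@]3(C)O[C@H]3C[C@H]12 | intermediate
26 | CNP0375295.2, 1E,3S,4S,6R,7R,10R | CC1(C)[C@H](Br)CC[C@@]2(C)O/C(=C/Br)[C@@]3(C)O[C@H]3C[C@H]12 | target

**Step count**
Total step count: 18
Longest linear sequence: 18 steps (fully linear from 1)

**Steps most likely to fail**

1. Step 17, dibromoolefination.
   - What may go wrong: the bulky, weakly nucleophilic ylide may fail to add to a carbonyl flanked by quaternary C3 and the tertiary C7–O group. The epoxide may also be opened at the temperature the addition needs.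
   - Fallback: it sets out from 24 and returns at 25.
   - The carbonyl is first methylenated with the small titanium methylidene released from Cp2TiMe2 (toluene, 70 °C, Petasis methylenation), giving the exocyclic methylene enol ether F1.
   - Bromine addition (Br2, CH2Cl2, −78 °C) gives the C1,C2-dibromide F2. DBU converts this in the same flask into the (Z)-bromomethylene enol ether F3.
   - A second bromine addition gives the tribromide F4, and DBU elimination delivers 25.

2. Step 10, invertive bromination.
   - What may go wrong: E2 loss toward C9 from the axial oxyphosphonium ion, or ionisation with a 1,2-methyl shift from C11, may outrun substitution at the neopentylic centre.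
   - Fallback: it sets out from 14 and returns at 16, bypassing 15.
   - Condensation with hydrazine (N2H4·H2O, Et3N, EtOH, reflux) gives the hydrazone F5.
   - The Barton vinyl halide synthesis (Br2, 2-tert-butyl-1,1,3,3-tetramethylguanidine, Et2O, 0 °C) gives the C9=C10 vinyl bromide F6. Only C9 offers a hydrogen, so there is no regiochemical choice.
   - The hydrogen atom transfer conditions of step 8 spare C–Br bonds. A hydrogen atom should add to C9, and the second hydrogen should reach the C10 bromo radical axially from the α face, leaving bromine equatorial (10R).

3. Step 18, monodebromination.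
   - What may go wrong: zerovalent palladium may ionise the allylic C3–O bond of the epoxide. A second hydrogenolysis or a radical-chain reduction of C10–Br may also compete.
   - Fallback: it sets out from 23 and returns at 26, so that palladium never meets the epoxide.
   - Olefination of 23 under neutral conditions (CBr4, PPh3, toluene, reflux) gives the dibromodiene F7.
   - Pd(PPh3)4/Bu3SnH removes the bromine cis to the ring oxygen and gives the (E)-bromodiene F8.
   - DMDO (acetone, −20 °C) should then epoxidise the trisubstituted C3=C4 alkene from the α face. The enol ether is less reactive because bromine deactivates it and the Br/C3-methyl clash twists it out of conjugation.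

**Further compounds**
F1 | step 17 | exocyclic methylene enol ether (C2=CH2) of the epoxy oxepane | CC1(C)[C@H](Br)CC[C@@]2(C)OC(=C)[C@@]3(C)O[C@H]3C[C@H]12
F2 | step 17 | C1,C2-dibromide (2-bromo-2-bromomethyl oxepane) | CC1(C)[C@H](Br)CC[C@@]2(C)OC(Br)(CBr)[C@@]3(C)O[C@H]3C[C@H]12
F3 | step 17 | (Z)-bromomethylene enol ether | CC1(C)[C@H](Br)CC[C@@]2(C)O/C(=C\Br)[C@@]3(C)O[C@H]3C[C@H]12
F4 | step 17 | tribromide (2-bromo-2-dibromomethyl oxepane) | CC1(C)[C@H](Br)CC[C@@]2(C)OC(Br)(C(Br)Br)[C@@]3(C)O[C@H]3C[C@H]12
F5 | step 10 | C10 hydrazone of ketone 14 | CC1(C)C(=NN)CC[C@@]2(C)OCCCC[C@H]12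
F6 | step 10 | C9=C10 vinyl bromide | CC1(C)C(Br)=CC[C@@]2(C)OCCCC[C@H]12
F7 | step 18 | dibromodiene (C2=C1Br2, C3(Me)=C4) | CC1(C)[C@H](Br)CC[C@@]2(C)OC(=C(Br)Br)C(C)=CC[C@H]12
F8 | step 18 | (E)-bromodiene | CC1(C)[C@H](Br)CC[C@@]2(C)O/C(=C/Br)C(C)=CC[C@H]12
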